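Cuts: first the C4(M)–O bond of the C4–O–C4 ether, which releases the all-cis flavan-3,4-diol unit L; then C4–C4a and O1–C2 in ring C of the middle unit M; last the interflavan bond C4(U)–C8(M).
Enabling feature: ring C of M has oxygen on C2 (as O1), C3 and C4. It is fused to ring A through C4a and the C8a oxygen, the last free ortho C–H/OH pair of a phloroglucinol ring whose other ortho carbon, C8, already holds U. C4–C3–C2 therefore maps onto an aldehyde–epoxide three-carbon unit.
Forward order: ring C of U comes with (−)-epicatechin and is arylated at C4 by 3,5-dibenzyloxyphenol. Ring C of M is closed by annulation with a cis-epoxy aldehyde, and the C4–OH of M is exchanged for an arylthio group. Silver activation then joins L through oxygen, and hydrogenolysis ends the route.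
Stereochemistry: C2/C3 of U and of L come from the two epicatechin enantiomers. C4 of U and C4 of M arise by attack on C4 cations anti to O3. C3 and C2 of M come from a Jacobsen–Katsuki epoxide (C2 by inversion). C4 of L arises by hydride addition to a 4-ketone anti to O3 and the aryl group.

Key step: step 8

Remark: U, M and L are the upper, middle and ether-bound flavan units, flavan numbering is used throughout and Bn is benzyl. It is assumed that (+)-epicatechin (2S,3S) can be bought as the single enantiomer, as (−)-epicatechin can.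

Step 1
Reactants: 1 (−)-epicatechin
Product: 2 5,7,3',4'-tetra-O-benzyl-(−)-epicatechin (2R,3R; 3-OH free)
Conditions: BnBr (4.2 equiv), K2CO3, DMF, 0 °C to rt, argon
Reagents that add atoms: benzyl bromide, BrCc1ccccc1
Why: Williamson ether synthesis in which K2CO3 ionises only the four phenols, so the secondary 3-OH stays free, and the mild base at low temperature avoids ring opening at C2, leaving both stereocentres untouched.

Step 2
Reactants: 2 5,7,3',4'-tetra-O-benzyl-(−)-epicatechin
Product: 3 3,5,7,3',4'-penta-O-benzyl-(−)-epicatechin (2R,3R)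
Conditions: NaH (1.5 equiv), BnBr (1.3 equiv), DMF, 0 °C to rt
Reagents that add atoms: benzyl bromide, BrCc1ccccc1
Why: Williamson ether synthesis of the remaining secondary alcohol with a strong base, which is safe now that no free phenol is left to open the pyran ring, so C2 and C3 are retained.

Step 3
Reactants: 3 3,5,7,3',4'-penta-O-benzyl-(−)-epicatechin
Product: 4 (2R,3R,4S)-penta-O-benzyl-4β-(2-ethoxyethoxy)epicatechin (2,3-cis-3,4-trans)
Conditions: DDQ (2 equiv), 2-ethoxyethanol (5 equiv), CH2Cl2, rt
Reagents that add atoms: 2-ethoxyethanol, CCOCCO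
Why: DDQ benzylic oxidation, in which hydride abstraction from C4 gives a cation stabilised by the 5,7-dibenzyloxy ring A and the alcohol adds from the face opposite the axial 3-OBn group, setting C4 trans to O3.

Step 4
Reactants: 4 (2R,3R,4S)-penta-O-benzyl-4β-(2-ethoxyethoxy)epicatechin; 5 3,5-dibenzyloxyphenol
Product: 6 penta-O-benzyl-4β-[2,4-bis(benzyloxy)-6-hydroxyphenyl]epicatechin (C4 aryl trans to O3)
Conditions: 5 (4 equiv), TMSOTf (0.2 equiv), CH2Cl2, −78 to −30 °C; aq NaHCO3
Reagents that add atoms: none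
Why: Friedel–Crafts alkylation of the kind used for 4→8 interflavan bonds, in which the C4 cation is attacked anti to the axial 3-OBn (aryl trans to O3), the two equivalent carbons of 5 between OH and OBn are less crowded than the one between two OBn groups, any aryl ether formed at oxygen re-ionises and returns to the ortho carbon, and the excess of 5 suppresses double alkylation.

Step 5
Reactants: 7 3,4-dibenzyloxybenzaldehyde
Product: 8 ethyl (Z)-3-[3,4-bis(benzyloxy)phenyl]prop-2-enoate
Conditions: (2-MeC6H4O)2P(O)CH2CO2Et (1.1 equiv), NaH (1.1 equiv), THF, −78 to 0 °C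
Reagents that add atoms: ethyl 2-[bis(2-methylphenoxy)phosphoryl]acetate, CCOC(=O)CP(=O)(Oc1ccccc1C)Oc1ccccc1C
Why: Ando variant of the Horner–Wadsworth–Emmons olefination, in which the electron-poor diaryl phosphonate makes elimination from the first-formed adduct fast and so gives the Z-cinnamate from aromatic aldehydes.

Step 6
Reactants: 8 ethyl (Z)-3-[3,4-bis(benzyloxy)phenyl]prop-2-enoate
Product: 9 ethyl (2S,3S)-3-[3,4-bis(benzyloxy)phenyl]oxirane-2-carboxylate (cis)
Conditions: (S,S)-[N,N'-bis(3,5-di-tert-butylsalicylidene)cyclohexane-1,2-diaminato]manganese chloride (5 mol %), 4-phenylpyridine N-oxide (0.25 equiv), aq NaOCl (pH 11.3), CH2Cl2, 4 °C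
Reagents that add atoms: sodium hypochlorite, [Na+].[O-]Cl
Why: Jacobsen–Katsuki epoxidation, for which Z-cinnamates are a proven substrate class: side-on approach of the cis-alkene to the oxo-manganese salen species of the (S,S)-ligand delivers oxygen to one face and sets both (2S,3S) centres, the N-oxide additive curbs leakage to the trans-epoxide (removed by chromatography), and the ester keeps the electron-rich aryl epoxide from ionising.

Step 7
Reactants: 9 ethyl (2S,3S)-3-[3,4-bis(benzyloxy)phenyl]oxirane-2-carboxylate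
Product: 10 (2S,3S)-3-[3,4-bis(benzyloxy)phenyl]oxirane-2-carbaldehyde (cis)
Conditions: i-Bu2AlH (1.05 equiv), toluene/CH2Cl2, −78 °C; MeOH, then aq potassium sodium tartrate
Reagents that add atoms: none
Why: Partial reduction of an ester with i-Bu2AlH, in which the aluminium hemiacetal, held by the neighbouring epoxide oxygen, persists at −78 °C and releases the aldehyde only on work-up without touching either epoxide carbon, and 10 is used at once without chromatography.

Step 8
Reactants: 6 penta-O-benzyl-4β-[2,4-bis(benzyloxy)-6-hydroxyphenyl]epicatechin; 10 (2S,3S)-3-[3,4-bis(benzyloxy)phenyl]oxirane-2-carbaldehyde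
Product: 13 nona-O-benzyl epicatechin-(4β→8)-epicatechin-4β-ol (M: 2R,3R,4S; free 3-OH and 4-OH), via chloromagnesium phenolate 11 (not isolated), via epoxy carbinol phenolate 12 (not isolated)
Conditions: i-PrMgCl (1.0 equiv, Et2O), 0 °C, Et2O removed in vacuo; CH2Cl2/toluene, 10 (1.2 equiv), −40 °C to rt; pH 7 phosphate buffer
Reagents that add atoms: isopropylmagnesium chloride, CC(C)[Mg]Cl (its MgCl is carried only by 11 and 12 and leaves on work-up)
Why: Proposed new method: phenolate 11 binds the aldehyde oxygen of 10 and delivers its only free ortho carbon (C4a of M) to the carbonyl through a six-membered chelate, and after rearomatisation the phenolate oxygen of 12 attacks the magnesium-activated epoxide at benzylic C2 from the rear, so that C4–C4a and O1–C2 form in one flask. The closest known reaction types are the ortho-specific hydroxyalkylation of halomagnesium phenolates with chiral alpha-oxygenated aldehydes and the 6-endo opening of aryl epoxides by phenols used in flavan-3-ol syntheses, and their combination on an epoxy aldehyde has not been described. The pyran ring closes 6-endo-tet, which should be preferred over 5-exo attack at C3 because the 3,4-dibenzyloxyphenyl group carries the positive charge that develops at C2. C3 keeps the epoxide configuration, C2 is set by inversion of the cis-epoxide (which gives the 2,3-cis relation), and C4 is set by attack on the aldehyde face left open when magnesium bridges the carbonyl and epoxide oxygens (syn adduct, 3,4-trans), an outcome that need not be perfect because C4 is ionised again in steps 9 and 16. Ortho rather than para C-alkylation is secured by the metal tether and by U blocking C8, while chloride in place of bromide and a non-polar medium should slow halohydrin formation (double inversion at C2), unimolecular opening and Payne migration by the C4 alkoxide. Material from the minor enantiomer of 10 becomes a diastereomer that chromatography should remove.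

Step 9
Reactants: 13 nona-O-benzyl epicatechin-(4β→8)-epicatechin-4β-ol
Product: 14 nona-O-benzyl 4β-(4-methylphenylthio)dimer (M: C4–S trans to the free 3-OH)
Conditions: 4-MeC6H4SH (1.5 equiv), BF3·OEt2 (0.2 equiv), CH2Cl2, −78 to −40 °C
Reagents that add atoms: 4-methylbenzenethiol, Cc1ccc(S)cc1
Why: Acid-catalysed thiolysis (SN1) as practised on flavan-4-ols and proanthocyanidins, in which only the C4 hydroxyl ionises, either C4 epimer of 13 gives the same ring-A-stabilised cation, and the thiol adds anti to the axial O3 so that C4–S stands trans to O3, at a temperature at which the interflavan bond is not cleaved.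

Step 10
Reactants: 14 nona-O-benzyl 4β-(4-methylphenylthio)dimer
Product: 15 deca-O-benzyl 4β-(4-methylphenylthio)dimer
Conditions: NaH (1.5 equiv), BnBr (1.3 equiv), DMF, 0 °C to rt
Reagents that add atoms: benzyl bromide, BrCc1ccccc1
Why: Williamson ether synthesis on the only free hydroxyl, the aryl sulfide being inert to NaH and BnBr, which removes O3 of M as a competing nucleophile for step 16 without touching a stereocentre.

Step 11
Reactants: 16 (+)-epicatechin
Product: 17 5,7,3',4'-tetra-O-benzyl-(+)-epicatechin (2S,3S; 3-OH free)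
Conditions: BnBr (4.2 equiv), K2CO3, DMF, 0 °C to rt, argon
Reagents that add atoms: benzyl bromide, BrCc1ccccc1
Why: Williamson ether synthesis as in step 1 on the enantiomer, selective for the four phenols and without effect on C2 or C3.

Step 12
Reactants: 17 5,7,3',4'-tetra-O-benzyl-(+)-epicatechin
Product: 18 3,5,7,3',4'-penta-O-benzyl-(+)-epicatechin (2S,3S)
Conditions: NaH (1.5 equiv), BnBr (1.3 equiv), DMF, 0 °C to rt
Reagents that add atoms: benzyl bromide, BrCc1ccccc1
Why: Williamson ether synthesis as in step 2, giving a 3-O group that cannot migrate to the cis hydroxyl installed later at C4.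

Step 13
Reactants: 18 3,5,7,3',4'-penta-O-benzyl-(+)-epicatechin
Product: 19 (2S,3S,4R)-3,5,7-tris(benzyloxy)-2-[3,4-bis(benzyloxy)phenyl]chroman-4-ol (2,3-cis-3,4-trans)
Conditions: DDQ (2 equiv), CH2Cl2/H2O (20:1), rt
Reagents that add atoms: water, O
Why: DDQ benzylic oxidation with water as the nucleophile, which adds to the C4 cation anti to the axial 3-OBn, the C4 configuration being of no consequence because step 14 erases it.

Step 14
Reactants: 19 (2S,3S,4R)-chroman-4-ol
Product: 20 (2S,3R)-3,5,7-tris(benzyloxy)-2-[3,4-bis(benzyloxy)phenyl]chroman-4-one (2,3-cis)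
Conditions: n-Pr4NRuO4 (5 mol %), N-methylmorpholine N-oxide (1.5 equiv), 4 Å MS, CH2Cl2, rt
Reagents that add atoms: none
Why: Ley–Griffith oxidation, whose neutral medium turns the acid-sensitive benzylic alcohol into the chromanone without ionising it and without enolising C3, so the 2,3-cis relation is kept.

Step 15
Reactants: 20 (2S,3R)-chroman-4-one
Product: 21 (2S,3S,4S)-3,5,7-tris(benzyloxy)-2-[3,4-bis(benzyloxy)phenyl]chroman-4-ol (all-cis)
Conditions: NaBH4 (2 equiv), THF/EtOH, −20 to 0 °C
Reagents that add atoms: none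
Why: Diastereoselective borohydride reduction of a cyclic ketone, in which hydride arrives axially on the face opposite the axial 3-OBn and the 2-aryl group so that the new pseudo-equatorial hydroxyl is cis to both, while the cold, weakly basic medium prevents epimerisation at C3.

Step 16
Reactants: 15 deca-O-benzyl 4β-(4-methylphenylthio)dimer; 21 (2S,3S,4S)-all-cis chroman-4-ol
Product: 22 pentadeca-O-benzyl trimer (C4 of M bound through oxygen to C4 of L; M 3,4-trans, L all-cis)
Conditions: 21 (1.5 equiv), AgBF4 (1.5 equiv), 2,6-di-tert-butyl-4-methylpyridine (2 equiv), 4 Å MS, THF, −40 to 0 °C, dark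
Reagents that add atoms: none
Why: Silver-promoted SN1 etherification of a flavan-4-yl thioether, the thiophilic activation known for C4 of flavans combined with the well-known capture of C4 cations by alcohols: the silver ion removes the thiolate without touching the free C4–OH of 21, the buffer prevents re-ionisation of the product, the hydroxyl oxygen is kinetically far more nucleophilic than the ring A carbons and adds anti to the axial 3-OBn of M (C4 of M trans to O3), and C4 of L keeps its configuration because its C–O bond is never broken.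

Step 17
Reactants: 22 pentadeca-O-benzyl trimer
Product: 23 target CNP0310719.1
Conditions: H2 (1 atm), Pd(OH)2/C, THF/EtOAc, rt, monitored closely; filtration, lyophilisation
Reagents that add atoms: none
Why: Catalytic hydrogenolysis of benzyl ethers, in which the fifteen unhindered O–CH2Ph bonds should cleave at 1 atm whereas the two inner C4–O bonds are secondary, flanked by ortho-substituted rings, and cannot lie flat on palladium, just as the equally benzylic C2–O1 bonds of flavans survive these conditions, and the neutral aprotic solvent avoids solvolysis so that no stereocentre is affected.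

Compound list
1 | (−)-epicatechin (2R,3R) | Oc1cc(O)c2c(c1)O[C@H](c1ccc(O)c(O)c1)[C@H](O)C2 | starting material
2 | 5,7,3',4'-tetra-O-benzyl-(−)-epicatechin | O(Cc9ccccc9)c1cc(OCc9ccccc9)c2c(c1)O[C@H](c1ccc(OCc9ccccc9)c(OCc9ccccc9)c1)[C@H](O)C2 | intermediate
3 | 3,5,7,3',4'-penta-O-benzyl-(−)-epicatechin | O(Cc9ccccc9)c1cc(OCc9ccccc9)c2c(c1)O[C@H](c1ccc(OCc9ccccc9)c(OCc9ccccc9)c1)[C@H](OCc9ccccc9)C2 | intermediate
4 | (2R,3R,4S)-penta-O-benzyl-4β-(2-ethoxyethoxy)epicatechin | O(Cc9ccccc9)c1cc(OCc9ccccc9)c2c(c1)O[C@H](c1ccc(OCc9ccccc9)c(OCc9ccccc9)c1)[C@H](OCc9ccccc9)[C@H]2OCCOCC | intermediate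
5 | 3,5-dibenzyloxyphenol | Oc1cc(OCc2ccccc2)cc(OCc2ccccc2)c1 | starting material
6 | penta-O-benzyl-4β-[2,4-bis(benzyloxy)-6-hydroxyphenyl]epicatechin | O(Cc9ccccc9)c1cc(OCc9ccccc9)c2c(c1)O[C@H](c1ccc(OCc9ccccc9)c(OCc9ccccc9)c1)[C@H](OCc9ccccc9)[C@H]2c1c(OCc9ccccc9)cc(OCc9ccccc9)cc1O | intermediate
7 | 3,4-dibenzyloxybenzaldehyde | O=Cc1ccc(OCc9ccccc9)c(OCc9ccccc9)c1 | starting material
8 | ethyl (Z)-3-[3,4-bis(benzyloxy)phenyl]prop-2-enoate | CCOC(=O)/C=C\c1ccc(OCc9ccccc9)c(OCc9ccccc9)c1 | intermediate
9 | ethyl (2S,3S)-3-[3,4-bis(benzyloxy)phenyl]oxirane-2-carboxylate (cis) | CCOC(=O)[C@H]1O[C@H]1c1ccc(OCc9ccccc9)c(OCc9ccccc9)c1 | intermediate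
10 | (2S,3S)-3-[3,4-bis(benzyloxy)phenyl]oxirane-2-carbaldehyde (cis) | O=C[C@H]1O[C@H]1c1ccc(OCc9ccccc9)c(OCc9ccccc9)c1 | intermediate
11 | chloromagnesium phenolate of 6 | O(Cc9ccccc9)c1cc(OCc9ccccc9)c2c(c1)O[C@H](c1ccc(OCc9ccccc9)c(OCc9ccccc9)c1)[C@H](OCc9ccccc9)[C@H]2c1c(OCc9ccccc9)cc(OCc9ccccc9)cc1O[Mg]Cl | intermediate
12 | chloromagnesium phenolate of the ortho-hydroxyalkylated phenol (C4a–C4 formed, epoxide intact) | O(Cc9ccccc9)c1cc(OCc9ccccc9)c2c(c1)O[C@H](c1ccc(OCc9ccccc9)c(OCc9ccccc9)c1)[C@H](OCc9ccccc9)[C@H]2c1c(OCc9ccccc9)cc(OCc9ccccc9)c([C@H](O)[C@H]3O[C@H]3c3ccc(OCc9ccccc9)c(OCc9ccccc9)c3)c1O[Mg]Cl | intermediate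
13 | nona-O-benzyl epicatechin-(4β→8)-epicatechin-4β-ol (free 3-OH and 4-OH on M) | O(Cc9ccccc9)c1cc(OCc9ccccc9)c2c(c1)O[C@H](c1ccc(OCc9ccccc9)c(OCc9ccccc9)c1)[C@H](OCc9ccccc9)[C@H]2c1c(OCc9ccccc9)cc(OCc9ccccc9)c2c1O[C@H](c1ccc(OCc9ccccc9)c(OCc9ccccc9)c1)[C@H](O)[C@H]2O | intermediate
14 | nona-O-benzyl 4β-(4-methylphenylthio)dimer (free 3-OH on M) | O(Cc9ccccc9)c1cc(OCc9ccccc9)c2c(c1)O[C@H](c1ccc(OCc9ccccc9)c(OCc9ccccc9)c1)[C@H](OCc9ccccc9)[C@H]2c1c(OCc9ccccc9)cc(OCc9ccccc9)c2c1O[C@H](c1ccc(OCc9ccccc9)c(OCc9ccccc9)c1)[C@H](O)[C@H]2Sc1ccc(C)cc1 | intermediate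
15 | deca-O-benzyl 4β-(4-methylphenylthio)dimer | O(Cc9ccccc9)c1cc(OCc9ccccc9)c2c(c1)O[C@H](c1ccc(OCc9ccccc9)c(OCc9ccccc9)c1)[C@H](OCc9ccccc9)[C@H]2c1c(OCc9ccccc9)cc(OCc9ccccc9)c2c1O[C@H](c1ccc(OCc9ccccc9)c(OCc9ccccc9)c1)[C@H](OCc9ccccc9)[C@H]2Sc1ccc(C)cc1 | intermediate
16 | (+)-epicatechin (2S,3S) | Oc1cc(O)c2c(c1)O[C@@H](c1ccc(O)c(O)c1)[C@@H](O)C2 | starting material
17 | 5,7,3',4'-tetra-O-benzyl-(+)-epicatechin | O(Cc9ccccc9)c1cc(OCc9ccccc9)c2c(c1)O[C@@H](c1ccc(OCc9ccccc9)c(OCc9ccccc9)c1)[C@@H](O)C2 | intermediate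
18 | 3,5,7,3',4'-penta-O-benzyl-(+)-epicatechin | O(Cc9ccccc9)c1cc(OCc9ccccc9)c2c(c1)O[C@@H](c1ccc(OCc9ccccc9)c(OCc9ccccc9)c1)[C@@H](OCc9ccccc9)C2 | intermediate
19 | (2S,3S,4R)-3,5,7-tris(benzyloxy)-2-[3,4-bis(benzyloxy)phenyl]chroman-4-ol (3,4-trans) | O(Cc9ccccc9)c1cc(OCc9ccccc9)c2c(c1)O[C@@H](c1ccc(OCc9ccccc9)c(OCc9ccccc9)c1)[C@@H](OCc9ccccc9)[C@@H]2O | intermediate
20 | (2S,3R)-3,5,7-tris(benzyloxy)-2-[3,4-bis(benzyloxy)phenyl]chroman-4-one | O(Cc9ccccc9)c1cc(OCc9ccccc9)c2c(c1)O[C@@H](c1ccc(OCc9ccccc9)c(OCc9ccccc9)c1)[C@@H](OCc9ccccc9)C2=O | intermediate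
21 | (2S,3S,4S)-3,5,7-tris(benzyloxy)-2-[3,4-bis(benzyloxy)phenyl]chroman-4-ol (all-cis) | O(Cc9ccccc9)c1cc(OCc9ccccc9)c2c(c1)O[C@@H](c1ccc(OCc9ccccc9)c(OCc9ccccc9)c1)[C@@H](OCc9ccccc9)[C@H]2O | intermediate
22 | pentadeca-O-benzyl trimer | O(Cc9ccccc9)c1cc(OCc9ccccc9)c2c(c1)O[C@H](c1ccc(OCc9ccccc9)c(OCc9ccccc9)c1)[C@H](OCc9ccccc9)[C@H]2c1c(OCc9ccccc9)cc(OCc9ccccc9)c2c1O[C@H](c1ccc(OCc9ccccc9)c(OCc9ccccc9)c1)[C@H](OCc9ccccc9)[C@H]2O[C@H]1c2c(OCc9ccccc9)cc(OCc9ccccc9)cc2O[C@@H](c2ccc(OCc9ccccc9)c(OCc9ccccc9)c2)[C@H]1OCc9ccccc9 | intermediate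
23 | CNP0310719.1, epicatechin-(4β→8)-epicatechin bound 4β→O→4 to all-cis (2S)-leucocyanidin | Oc1cc(O)c2c(c1)O[C@H](c1ccc(O)c(O)c1)[C@H](O)[C@H]2c1c(O)cc(O)c2c1O[C@H](c1ccc(O)c(O)c1)[C@H](O)[C@H]2O[C@H]1c2c(O)cc(O)cc2O[C@@H](c2ccc(O)c(O)c2)[C@H]1O | target

Total step count: 17.
Longest linear sequence: 9 steps (1, 2, 3, 4, 8, 9, 10, 16, 17).

Steps most likely to fail

Step 8. The sequence may halt after C–C bond formation. The epoxide may ionise at C2 before the phenolate arrives, which erodes the 2,3-cis relation. Alternatively, 5-exo attack at C3 or loss of the new benzylic alkoxide to an ortho-quinone methide may take over. The fallback uses known chemistry and sets out from 4 and 2. TMSOTf-catalysed Friedel–Crafts coupling of 4 with an excess of 2 in CH2Cl2 at −78 °C should give nona-O-benzyl epicatechin-(4β→8)-epicatechin F1. DDQ in wet CH2Cl2 should then oxidise its only benzylic CH2 group, C4 of the lower unit, with water adding anti to O3. This comes back to the route at 13.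

Step 16. The cation may be captured by C8 or C6 of ring A of 21 instead of by its hydroxyl. It may lose H3 to give a flav-3-ene. Adventitious acid may also ionise the L side of the new ether and epimerise C4 of L. The fallback blocks and deactivates ring A of the acceptor and sets out from 21 and 15. NBS (2 equiv) in CH2Cl2 at −78 to 0 °C should give the 6,8-dibromo all-cis alcohol F2. The same silver activation of 15 should then give the 6,8-dibromo pentadeca-O-benzyl trimer F3. H2 over Pd(OH)2/C with Et3N (2 equiv) should remove bromine and benzyl groups together, which comes back to the route at 23.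

Step 17. The inner C4–O–C4 ether may be cleaved on the palladium surface during the slower removal of the three aliphatic benzyl ethers. The freed ring A phenols may also expel the ether oxygen through a quinone methide. The fallback replaces surface hydrogenolysis by electron transfer, sets out from 22 and comes back at 23. It uses lithium 4,4'-di-tert-butylbiphenylide in THF at −78 °C, followed by a cold quench with degassed acetic acid. Electrons should enter the unsubstituted phenyl rings of the benzyl groups far more readily than the di- and trioxygenated rings that flank the inner C–O bonds. No new isolated compound arises.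

Further compounds
F1 | step 8 | nona-O-benzyl epicatechin-(4β→8)-epicatechin (free 3-OH on the lower unit) | O(Cc9ccccc9)c1cc(OCc9ccccc9)c2c(c1)O[C@H](c1ccc(OCc9ccccc9)c(OCc9ccccc9)c1)[C@H](OCc9ccccc9)[C@H]2c1c(OCc9ccccc9)cc(OCc9ccccc9)c2c1O[C@H](c1ccc(OCc9ccccc9)c(OCc9ccccc9)c1)[C@H](O)C2
F2 | step 16 | (2S,3S,4S)-6,8-dibromo-3,5,7-tris(benzyloxy)-2-[3,4-bis(benzyloxy)phenyl]chroman-4-ol (all-cis) | O(Cc9ccccc9)c1c(Br)c(OCc9ccccc9)c2c(c1Br)O[C@@H](c1ccc(OCc9ccccc9)c(OCc9ccccc9)c1)[C@@H](OCc9ccccc9)[C@H]2O
F3 | step 16 | pentadeca-O-benzyl trimer with bromine at C6 and C8 of L | O(Cc9ccccc9)c1cc(OCc9ccccc9)c2c(c1)O[C@H](c1ccc(OCc9ccccc9)c(OCc9ccccc9)c1)[C@H](OCc9ccccc9)[C@H]2c1c(OCc9ccccc9)cc(OCc9ccccc9)c2c1O[C@H](c1ccc(OCc9ccccc9)c(OCc9ccccc9)c1)[C@H](OCc9ccccc9)[C@H]2O[C@H]1c2c(OCc9ccccc9)c(Br)c(OCc9ccccc9)c(Br)c2O[C@@H](c2ccc(OCc9ccccc9)c(OCc9ccccc9)c2)[C@H]1OCc9ccccc9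
F0 | step 17 | none | none
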